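**Retrosynthetic overview**

1. Erylatissin C, a (2S)-flavanone, comes from removal of two MOM ethers, and the protected flavanone from Wacker-type oxidation at C4 of a (2S)-2-aryl-2H-chromene, so the ketone appears only after ring C exists.
2. The plan rests on C2 of ring C: an sp3 carbon bonded to O1, H, C1' of ring B and C3, and tied to C4a of ring A only through C3–C4. While C3=C4 is an alkene, C2 is an allylic, benzylic ether with no carbonyl beside it and cannot epimerise by enolisation or ring opening.
3. Key disconnection: the C3=C4 bond, by ring-closing metathesis of an (S)-1-arylallyl 2-vinylaryl ether. Rings A and B are bought as arenes; ring C is the only ring made.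
4. The C2–O1 bond and the S centre come from an iridium-catalysed, branched-selective allylic etherification of the ring B cinnamyl methyl carbonate with the ring A 2-vinylphenoxide.
5. Ring B piece: 3-bromo-4,5-dihydroxybenzaldehyde (4-O-methylation, MOM, Suzuki prenylation, Horner–Wadsworth–Emmons, reduction, carbonate). Ring A piece: 2,4-dihydroxybenzaldehyde (4-O-MOM, Wittig).

Key step: step 10

Assumption: in step 9 the (Sa,Sc,Sc) phosphoramidite is taken to give the S ether, by analogy with the parent cinnamyl carbonate and phenoxide; if the first experiment shows the opposite sense, the equally available (Ra,Rc,Rc) ligand is used instead.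

**Route**

Step 1
Reactants: 1 2,4-dihydroxybenzaldehyde
Product: 2 2-hydroxy-4-(methoxymethoxy)benzaldehyde
Conditions: MOMCl (1.05 equiv), K2CO3, acetone, 0 °C to rt
Reagents that add atoms: chloromethyl methyl ether, COCCl
Why: Williamson-type MOM protection, in which the 4-OH is the more acidic and accessible phenol while the 2-OH is held in a hydrogen bond to the aldehyde, so one equivalent of MOMCl with a mild base should protect O4 only.

Step 2
Reactants: 2 2-hydroxy-4-(methoxymethoxy)benzaldehyde
Product: 3 5-(methoxymethoxy)-2-vinylphenol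
Conditions: Ph3PCH3Br (2.2 equiv), KOt-Bu (2.2 equiv), THF, 0 °C to rt; aq NH4Cl work-up, stored cold with BHT
Reagents that add atoms: methyltriphenylphosphonium bromide, C[P+](c1ccccc1)(c1ccccc1)c1ccccc1.[Br-]
Why: Wittig methylenation with excess ylide, the first equivalent deprotonating the phenol and the second converting the aldehyde of the phenoxide into the vinyl group.

Step 3
Reactants: 4 3-bromo-4,5-dihydroxybenzaldehyde
Product: 5 3-bromo-5-hydroxy-4-methoxybenzaldehyde
Conditions: MeI (1.1 equiv), Li2CO3 (1.2 equiv), DMF, 40 °C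
Reagents that add atoms: iodomethane, CI
Why: Regioselective Williamson O-methylation, since the 4-OH (para to the aldehyde, ortho to bromine) is the most acidic phenol and a weak base in limiting amount should form and alkylate only that phenoxide.

Step 4
Reactants: 5 3-bromo-5-hydroxy-4-methoxybenzaldehyde
Product: 6 3-bromo-4-methoxy-5-(methoxymethoxy)benzaldehyde
Conditions: MOMCl, i-Pr2NEt, CH2Cl2, 0 °C to rt
Reagents that add atoms: chloromethyl methyl ether, COCCl
Why: Standard MOM protection of the one remaining phenol under amine base, which leaves the aldehyde and the aryl bromide untouched.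

Step 5
Reactants: 6 3-bromo-4-methoxy-5-(methoxymethoxy)benzaldehyde; 7 prenylboronic acid pinacol ester
Product: 8 4-methoxy-3-(methoxymethoxy)-5-(3-methylbut-2-enyl)benzaldehyde
Conditions: 7 (1.5 equiv), PdCl2(IPent)(3-chloropyridine) (2 mol %; IPent = 1,3-bis[2,6-di(pentan-3-yl)phenyl]imidazol-2-ylidene), aq KOH, THF, 65 °C
Reagents that add atoms: none
Why: Suzuki–Miyaura coupling of an allylboronate, in which the bulky N-heterocyclic carbene on palladium lets the allylpalladium intermediate equilibrate and reductively eliminate at the unsubstituted carbon, which should give the linear prenyl arene and not the 1,1-dimethylallyl isomer.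

Step 6
Reactants: 8 4-methoxy-3-(methoxymethoxy)-5-(3-methylbut-2-enyl)benzaldehyde
Product: 9 ethyl (E)-3-[4-methoxy-3-(methoxymethoxy)-5-(3-methylbut-2-enyl)phenyl]acrylate
Conditions: (EtO)2P(O)CH2CO2Et, NaH, THF, 0 °C to rt
Reagents that add atoms: triethyl phosphonoacetate, CCOC(=O)CP(=O)(OCC)OCC
Why: Horner–Wadsworth–Emmons olefination of a non-enolisable aryl aldehyde with a stabilised phosphonate anion, which should give the (E)-cinnamate.

Step 7
Reactants: 9 ethyl (E)-3-[4-methoxy-3-(methoxymethoxy)-5-(3-methylbut-2-enyl)phenyl]acrylate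
Product: 10 (E)-3-[4-methoxy-3-(methoxymethoxy)-5-(3-methylbut-2-enyl)phenyl]prop-2-en-1-ol
Conditions: i-Bu2AlH (2.2 equiv), CH2Cl2, −78 °C; aq potassium sodium tartrate work-up
Reagents that add atoms: none
Why: 1,2-Reduction of the unsaturated ester by the aluminium hydride at low temperature should give the allylic alcohol without touching either alkene or the MOM acetal.

Step 8
Reactants: 10 (E)-3-[4-methoxy-3-(methoxymethoxy)-5-(3-methylbut-2-enyl)phenyl]prop-2-en-1-ol
Product: 11 methyl (E)-3-[4-methoxy-3-(methoxymethoxy)-5-(3-methylbut-2-enyl)phenyl]allyl carbonate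
Conditions: ClCO2Me, pyridine, CH2Cl2, 0 °C
Reagents that add atoms: methyl chloroformate, COC(=O)Cl
Why: Acylation of the primary allylic alcohol with a chloroformate installs the carbonate leaving group needed for iridium allyl chemistry.

Step 9
Reactants: 11 methyl (E)-3-[4-methoxy-3-(methoxymethoxy)-5-(3-methylbut-2-enyl)phenyl]allyl carbonate; 3 5-(methoxymethoxy)-2-vinylphenol
Product: 13 (S)-1-[4-methoxy-3-(methoxymethoxy)-5-(3-methylbut-2-enyl)phenyl]allyl 5-(methoxymethoxy)-2-vinylphenyl ether, via lithium 5-(methoxymethoxy)-2-vinylphenoxide 12 (not isolated)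
Conditions: 3 (1.5 equiv), LiN(SiMe3)2, THF, 0 °C; then 11, [Ir(cod)Cl]2 (2 mol %), (Sa,Sc,Sc)-O,O'-(1,1'-binaphthyl-2,2'-diyl) N,N-bis(1-phenylethyl)phosphoramidite (4 mol %, preactivated with n-PrNH2, volatiles removed), THF, rt to 50 °C
Reagents that add atoms: none
Why: Iridium-catalysed asymmetric allylic etherification, in which the cyclometalated iridium–phosphoramidite complex ionises the linear carbonate to a (π-allyl)iridium species that the phenoxide attacks at the aryl-substituted terminus to give the branched ether, the (Sa,Sc,Sc) ligand directing attack to the face that sets C2 as S.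

Step 10
Reactants: 13 (S)-1-[4-methoxy-3-(methoxymethoxy)-5-(3-methylbut-2-enyl)phenyl]allyl 5-(methoxymethoxy)-2-vinylphenyl ether
Product: 14 (2S)-7-(methoxymethoxy)-2-[4-methoxy-3-(methoxymethoxy)-5-(3-methylbut-2-enyl)phenyl]-2H-chromene
Conditions: RuCl2(=CHPh)(PCy3)(H2IMes) (second-generation Grubbs catalyst, 3–5 mol %), CH2Cl2 (0.01 M), rt to 40 °C, argon sparge, exclusion of light
Reagents that add atoms: none
Why: The ruthenium benzylidene exchanges onto one of the two monosubstituted vinyl groups, the resulting carbene undergoes intramolecular [2+2] addition to the other vinyl group, and cycloreversion of the ruthenacyclobutane expels ethene and forms the C3=C4 bond. This is ring-closing olefin metathesis of an allyl 2-vinylphenyl ether, the established way to 2H-chromenes. Ring C closes as a six-membered ring by joining the terminal carbons of the allylic vinyl group on C2 and the styrene vinyl group on C4a. No stereocentre is created; the S centre at C2 from step 9 is carried through because neither the C2–O nor the C2–H bond is touched and no carbonyl flanks C2. The step needs chemoselectivity among three alkenes, which the substrate provides: the prenyl alkene is trisubstituted and sits meta to the allylic carbon, so it reacts far more slowly and cannot close a ring. Low catalyst loading, removal of ethene and a short reaction time should keep the prenyl group out of secondary metathesis.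

Step 11
Reactants: 14 (2S)-7-(methoxymethoxy)-2-[4-methoxy-3-(methoxymethoxy)-5-(3-methylbut-2-enyl)phenyl]-2H-chromene
Product: 15 (2S)-7-(methoxymethoxy)-2-[4-methoxy-3-(methoxymethoxy)-5-(3-methylbut-2-enyl)phenyl]chroman-4-one
Conditions: PdCl2 (20 mol %), CuCl (1 equiv), O2 (1 atm), DMF/H2O 7:1, rt to 40 °C, dark
Reagents that add atoms: water, O
Why: Wacker-type oxidation of an internal alkene, in which hydroxypalladation by divalent palladium should place oxygen on benzylic C4 (the carbon best able to carry positive charge through the ortho and para oxygen donors of ring A, and distal to the electron-withdrawing allylic C2–O bond), β-hydride elimination and tautomerisation then giving the C4 ketone while the trisubstituted prenyl alkene binds palladium too weakly to compete.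

Step 12
Reactants: 15 (2S)-7-(methoxymethoxy)-2-[4-methoxy-3-(methoxymethoxy)-5-(3-methylbut-2-enyl)phenyl]chroman-4-one
Product: 16 erylatissin C, (2S)-7-hydroxy-2-[3-hydroxy-4-methoxy-5-(3-methylbut-2-enyl)phenyl]chroman-4-one
Conditions: 3 M aq HCl, MeOH, 40 °C
Reagents that add atoms: none
Why: Acid-catalysed acetal exchange with methanol removes both MOM ethers; C2 should hold because flavanone ring opening to the chalcone is base-promoted, and the prenyl group has only a methoxy neighbour, so it cannot cyclise onto a phenol.

**Compound list**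

1 | 2,4-dihydroxybenzaldehyde | O=Cc1ccc(O)cc1O | starting material
2 | 2-hydroxy-4-(methoxymethoxy)benzaldehyde | O=Cc1ccc(OCOC)cc1O | intermediate
3 | 5-(methoxymethoxy)-2-vinylphenol | C=Cc1ccc(OCOC)cc1O | intermediate
4 | 3-bromo-4,5-dihydroxybenzaldehyde | O=Cc1cc(O)c(O)c(Br)c1 | starting material
5 | 3-bromo-5-hydroxy-4-methoxybenzaldehyde | O=Cc1cc(O)c(OC)c(Br)c1 | intermediate
6 | 3-bromo-4-methoxy-5-(methoxymethoxy)benzaldehyde | O=Cc1cc(OCOC)c(OC)c(Br)c1 | intermediate
7 | prenylboronic acid pinacol ester | CC(C)=CCB1OC(C)(C)C(C)(C)O1 | starting material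
8 | 4-methoxy-3-(methoxymethoxy)-5-(3-methylbut-2-enyl)benzaldehyde | O=Cc1cc(OCOC)c(OC)c(CC=C(C)C)c1 | intermediate
9 | ethyl (E)-3-[4-methoxy-3-(methoxymethoxy)-5-(3-methylbut-2-enyl)phenyl]acrylate | CCOC(=O)/C=C/c1cc(OCOC)c(OC)c(CC=C(C)C)c1 | intermediate
10 | (E)-3-[4-methoxy-3-(methoxymethoxy)-5-(3-methylbut-2-enyl)phenyl]prop-2-en-1-ol | OC/C=C/c1cc(OCOC)c(OC)c(CC=C(C)C)c1 | intermediate
11 | methyl (E)-3-[4-methoxy-3-(methoxymethoxy)-5-(3-methylbut-2-enyl)phenyl]allyl carbonate | COC(=O)OC/C=C/c1cc(OCOC)c(OC)c(CC=C(C)C)c1 | intermediate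
12 | lithium 5-(methoxymethoxy)-2-vinylphenoxide | [Li+].[O-]c1cc(OCOC)ccc1C=C | intermediate (not isolated)
13 | (S)-1-[4-methoxy-3-(methoxymethoxy)-5-(3-methylbut-2-enyl)phenyl]allyl 5-(methoxymethoxy)-2-vinylphenyl ether | COc1c(OCOC)cc([C@@H](Oc2cc(OCOC)ccc2C=C)C=C)cc1CC=C(C)C | intermediate
14 | (2S)-7-(methoxymethoxy)-2-[4-methoxy-3-(methoxymethoxy)-5-(3-methylbut-2-enyl)phenyl]-2H-chromene | COc1c(OCOC)cc([C@@H]2C=Cc3ccc(OCOC)cc3O2)cc1CC=C(C)C | intermediate
15 | (2S)-7-(methoxymethoxy)-2-[4-methoxy-3-(methoxymethoxy)-5-(3-methylbut-2-enyl)phenyl]chroman-4-one | COc1c(OCOC)cc([C@@H]2CC(=O)c3ccc(OCOC)cc3O2)cc1CC=C(C)C | intermediate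
16 | erylatissin C, (2S)-7-hydroxy-2-[3-hydroxy-4-methoxy-5-(3-methylbut-2-enyl)phenyl]chroman-4-one | COc1c(O)cc([C@@H]2CC(=O)c3ccc(O)cc3O2)cc1CC=C(C)C | target

**Step count**

Total: 12 steps. Longest linear sequence: 10 steps (steps 3 to 12, from 4); the ring A branch (steps 1 and 2) joins at step 9.

**Steps most likely to fail**

Step 11 (Wacker-type oxidation). Hydroxypalladation of the internal ring alkene may be slow, oxygen may be delivered to C3, the prenyl alkene may be oxidised on long exposure, or β-hydride elimination toward C2 may flatten the stereocentre. The fallback builds the C4 oxygen into the metathesis substrate and sets out from carbonate 11. Commercial 2,4-dihydroxyacetophenone is protected with MOMCl and K2CO3 to give 1-[2-hydroxy-4-(methoxymethoxy)phenyl]ethanone F1. F1 is coupled with 11 in the presence of LiN(SiMe3)2 under the iridium conditions of step 9 to give 1-[2-{(S)-1-[4-methoxy-3-(methoxymethoxy)-5-(3-methylbut-2-enyl)phenyl]allyloxy}-4-(methoxymethoxy)phenyl]ethanone F2. KN(SiMe3)2 and TBSCl in THF at −78 °C convert the methyl ketone into the tert-butyldimethylsilyl enol ether of F2, F3. Silyl enol ether–ene ring-closing metathesis with the second-generation Grubbs catalyst in warm toluene gives (2S)-4-(tert-butyldimethylsilyloxy)-7-(methoxymethoxy)-2-[4-methoxy-3-(methoxymethoxy)-5-(3-methylbut-2-enyl)phenyl]-2H-chromene F4. Bu4NF buffered with AcOH at 0 °C releases the ketone and the sequence comes back to the route at 15.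

Step 9 (iridium allylic etherification). The branched ether carries an electron-rich aryl group and may re-ionise on the catalyst, drifting to the linear cinnamyl ether and losing enantiopurity; the vinylphenol may also polymerise. The fallback forms the aryl–oxygen bond instead of the allyl–oxygen bond, so no allyl metal species is generated, and sets out from aldehyde 8. CH2=CHMgBr in THF gives racemic 1-[4-methoxy-3-(methoxymethoxy)-5-(3-methylbut-2-enyl)phenyl]prop-2-en-1-ol F5. Candida antarctica lipase B with vinyl acetate should acylate the R alcohol, following the usual preference of this lipase for secondary alcohols with one large and one medium substituent. This leaves (S)-1-[4-methoxy-3-(methoxymethoxy)-5-(3-methylbut-2-enyl)phenyl]prop-2-en-1-ol F6 and gives (R)-1-[4-methoxy-3-(methoxymethoxy)-5-(3-methylbut-2-enyl)phenyl]allyl acetate F7, which is separated. Commercial 2-fluoro-4-hydroxybenzaldehyde is protected with MOMCl and i-Pr2NEt to give 2-fluoro-4-(methoxymethoxy)benzaldehyde F8. The sodium alkoxide of F6 (NaH, DMF, 0 °C to rt) displaces fluoride from F8 by nucleophilic aromatic substitution, with retention at carbon because the carbinol C–O bond is not broken, giving 2-{(S)-1-[4-methoxy-3-(methoxymethoxy)-5-(3-methylbut-2-enyl)phenyl]allyloxy}-4-(methoxymethoxy)benzaldehyde F9. Wittig methylenation (Ph3PCH3Br, KOt-Bu) of F9 comes back to the route at 13.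

Step 5 (Suzuki prenylation). Transmetalation through the γ-carbon followed by fast reductive elimination may give the 1,1-dimethylallyl isomer, and the aldehyde may disproportionate under aqueous hydroxide. The fallback removes the regiochemical question by using a symmetrical allyl group and sets out from bromide 6. Coupling with allylboronic acid pinacol ester (Pd(PPh3)4, aq K3PO4, THF, 65 °C) gives 3-allyl-4-methoxy-5-(methoxymethoxy)benzaldehyde F10. Cross-metathesis of F10 with excess 2-methyl-2-butene (second-generation Grubbs catalyst, 40 °C) comes back to the route at 8.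

**Further compounds**

F1 | step 11 | 1-[2-hydroxy-4-(methoxymethoxy)phenyl]ethanone | CC(=O)c1ccc(OCOC)cc1O
F2 | step 11 | 1-[2-{(S)-1-[4-methoxy-3-(methoxymethoxy)-5-(3-methylbut-2-enyl)phenyl]allyloxy}-4-(methoxymethoxy)phenyl]ethanone | COc1c(OCOC)cc([C@@H](Oc2cc(OCOC)ccc2C(C)=O)C=C)cc1CC=C(C)C
F3 | step 11 | tert-butyldimethylsilyl enol ether of F2 | COc1c(OCOC)cc([C@@H](Oc2cc(OCOC)ccc2C(=C)O[Si](C)(C)C(C)(C)C)C=C)cc1CC=C(C)C
F4 | step 11 | (2S)-4-(tert-butyldimethylsilyloxy)-7-(methoxymethoxy)-2-[4-methoxy-3-(methoxymethoxy)-5-(3-methylbut-2-enyl)phenyl]-2H-chromene | COc1c(OCOC)cc([C@@H]2C=C(O[Si](C)(C)C(C)(C)C)c3ccc(OCOC)cc3O2)cc1CC=C(C)C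
F5 | step 9 | racemic 1-[4-methoxy-3-(methoxymethoxy)-5-(3-methylbut-2-enyl)phenyl]prop-2-en-1-ol | COc1c(OCOC)cc(C(O)C=C)cc1CC=C(C)C
F6 | step 9 | (S)-1-[4-methoxy-3-(methoxymethoxy)-5-(3-methylbut-2-enyl)phenyl]prop-2-en-1-ol | COc1c(OCOC)cc([C@@H](O)C=C)cc1CC=C(C)C
F7 | step 9 | (R)-1-[4-methoxy-3-(methoxymethoxy)-5-(3-methylbut-2-enyl)phenyl]allyl acetate | COc1c(OCOC)cc([C@H](OC(C)=O)C=C)cc1CC=C(C)C
F8 | step 9 | 2-fluoro-4-(methoxymethoxy)benzaldehyde | O=Cc1ccc(OCOC)cc1F
F9 | step 9 | 2-{(S)-1-[4-methoxy-3-(methoxymethoxy)-5-(3-methylbut-2-enyl)phenyl]allyloxy}-4-(methoxymethoxy)benzaldehyde | COc1c(OCOC)cc([C@@H](Oc2cc(OCOC)ccc2C=O)C=C)cc1CC=C(C)C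
F10 | step 5 | 3-allyl-4-methoxy-5-(methoxymethoxy)benzaldehyde | O=Cc1cc(OCOC)c(OC)c(CC=C)c1
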